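**Plan**

1. Rings: A = seven-membered carbocycle that holds the enol carbon; B = piperidine; C = pyrrolidine; D = cycloheptenone; E = five-membered fulvene ring.
2. Cuts, backwards: hydroxyfulvene to a cyclopentadienyl ester carbinol (oxidation and tautomerization; ester from an enol triflate); the CH2–CH2 bond of ring D by removal of one carbon (ring expansion of a cyclohexenone); the bond from the enol carbon to ring E (aldol, ring A); ring E plus the D/E fusion bond (Pauson–Khand); N–CH2 and CH–CH(CH3) of ring B (double alkylation); the lactam C–N of ring C and the bond from the quaternary carbon to its CH neighbour (Ireland–Claisen).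
3. Forward: ring C (as lactam) → ring B → six-membered ring D and ring E in one step → ring A → ring D enlarged to seven members → ester, then fulvene.
4. Stereochemistry: the N–CH carbon of ring C is bought as D-glutamic acid; the quaternary methyl carbon and the neighbouring CH follow from it in one Ireland–Claisen event (chair, Z-alkene, 1,3-allylic strain); the methyl-bearing CH of ring B comes from (S)-propane-1,2-diol cyclic sulfate with inversion; the last ring B CH is set by equilibration to the equatorial position.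
5. Enabling feature: in the six-membered ring D ketone the carbonyl carbon lies between a CH2 and the fully substituted sp2 carbon shared with ring E. That carbon is the β-carbon of the ring E cyclopentenone (an ene-dione) and cannot migrate, so an inserted carbon can only take over the CH2, and the cyclohexenone from the Pauson–Khand reaction becomes the cycloheptenone.

Key step: step 18

Remark: the CH centres made at the D/E ring fusion (step 14), at the two aldol carbons (step 16) and at the silyl-bearing carbon (step 18) are transient (all end as sp2 carbons or CH2) and are written without configuration.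

**Route**

Step 1
Reactants: 1 but-3-yn-1-ol
Product: 2 tert-butyl(but-3-yn-1-yloxy)diphenylsilane
Conditions: TBDPSCl, imidazole, DMF, 0 °C to rt
Reagents that add atoms: tert-butylchlorodiphenylsilane CC(C)(C)[Si](Cl)(c1ccccc1)c1ccccc1
Why: Imidazole-promoted silylation of the primary alcohol; the TBDPS ether is chosen because it must later survive CF3CO2H, LiAlH4 and aqueous HCl.

Step 2
Reactants: 2 tert-butyl(but-3-yn-1-yloxy)diphenylsilane; 3 methyl 4-chloro-4-oxobutanoate
Product: 4 methyl 8-(tert-butyldiphenylsilyloxy)-4-oxooct-5-ynoate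
Conditions: PdCl2(PPh3)2 (2 mol %), CuI (4 mol %), Et3N, THF, rt
Reagents that add atoms: none
Why: Acyl Sonogashira coupling (oxidative addition of the acid chloride, transmetallation from the copper acetylide, reductive elimination) should give the ynone and leave the methyl ester alone.

Step 3
Reactants: 4 methyl 8-(tert-butyldiphenylsilyloxy)-4-oxooct-5-ynoate
Product: 5 methyl 3-{2-[4-(tert-butyldiphenylsilyloxy)but-1-ynyl]-1,3-dioxolan-2-yl}propanoate
Conditions: Me3SiOCH2CH2OSiMe3, Me3SiOTf (5 mol %), CH2Cl2, −78 to −20 °C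
Reagents that add atoms: 1,2-bis(trimethylsilyloxy)ethane C[Si](C)(C)OCCO[Si](C)(C)C
Why: Silyl triflate-catalysed ketalization with the bis-silyl glycol ether masks the ynone carbonyl without conjugate addition, so that this carbon stays inert until step 17.

Step 4
Reactants: 5 methyl 3-{2-[4-(tert-butyldiphenylsilyloxy)but-1-ynyl]-1,3-dioxolan-2-yl}propanoate
Product: 6 3-{2-[4-(tert-butyldiphenylsilyloxy)but-1-ynyl]-1,3-dioxolan-2-yl}propanoic acid
Conditions: LiOH, THF/H2O, 0 °C; then 1 M HCl to pH 4
Reagents that add atoms: lithium hydroxide [Li+].[OH-]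
Why: Ester saponification; the dioxolane (deactivated by the alkyne) and the silyl ether should tolerate base and the brief mild acidification.

Step 5
Reactants: 7 Boc-D-Glu(OMe)-OH; 8 Meldrum's acid
Product: 10 tert-butyl (2R)-2-(3-methoxy-3-oxopropyl)-3,5-dioxopyrrolidine-1-carboxylate, via acyl Meldrum's acid 9 (not isolated)
Conditions: EDC·HCl, DMAP, CH2Cl2, 0 °C to rt; then EtOAc, reflux
Reagents that add atoms: none
Why: Tetramic acid synthesis: carbodiimide C-acylation of Meldrum's acid, then thermal loss of acetone and CO2 to an acyl ketene that the carbamate nitrogen traps, a sequence that is expected to keep the α-amino carbon intact.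

Step 6
Reactants: 10 tert-butyl (2R)-2-(3-methoxy-3-oxopropyl)-3,5-dioxopyrrolidine-1-carboxylate
Product: 11 tert-butyl (2R)-2-(3-methoxy-3-oxopropyl)-5-oxo-3-(tosyloxy)-2,5-dihydro-1H-pyrrole-1-carboxylate
Conditions: TsCl, iPr2NEt, CH2Cl2, 0 °C
Reagents that add atoms: 4-toluenesulfonyl chloride Cc1ccc(cc1)S(Cl)(=O)=O
Why: O-Sulfonylation of the vinylogous acid gives an enol tosylate that acts as a vinylogous acyl electrophile.

Step 7
Reactants: 11 tert-butyl (2R)-2-(3-methoxy-3-oxopropyl)-5-oxo-3-(tosyloxy)-2,5-dihydro-1H-pyrrole-1-carboxylate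
Product: 12 tert-butyl (2R)-2-(3-methoxy-3-oxopropyl)-3-methyl-5-oxo-2,5-dihydro-1H-pyrrole-1-carboxylate
Conditions: MeZnCl, PdCl2(dppf) (5 mol %), THF, 50 °C
Reagents that add atoms: methylzinc chloride C[Zn]Cl
Why: Negishi coupling of the β-tosyloxy enamide under non-basic conditions installs the future angular methyl on a ring alkene whose geometry is fixed cis.

Step 8
Reactants: 12 tert-butyl (2R)-2-(3-methoxy-3-oxopropyl)-3-methyl-5-oxo-2,5-dihydro-1H-pyrrole-1-carboxylate
Product: 14 methyl (4R,5Z)-4-(tert-butoxycarbonylamino)-7-hydroxy-5-methylhept-5-enoate, via Z-enal 13 (not isolated)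
Conditions: NaBH4, CeCl3·7H2O, MeOH, −20 to 0 °C
Reagents that add atoms: none
Why: Luche 1,2-reduction of the imide-like N-Boc lactam carbonyl, opening of the hemiaminal and immediate reduction of the enal should give the allylic alcohol with the Z geometry inherited from the five-membered ring.

Step 9
Reactants: 14 methyl (4R,5Z)-4-(tert-butoxycarbonylamino)-7-hydroxy-5-methylhept-5-enoate; 6 3-{2-[4-(tert-butyldiphenylsilyloxy)but-1-ynyl]-1,3-dioxolan-2-yl}propanoic acid
Product: 15 allyl ester of acid 6 with alcohol 14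
Conditions: EDC·HCl, DMAP, CH2Cl2, rt
Reagents that add atoms: none
Why: Steglich esterification of the primary allylic alcohol.

Step 10
Reactants: 15 allyl ester of acid 6 with alcohol 14
Product: 17 rearranged pent-4-enoic acid (C3 quaternary with methyl and vinyl; C2 carries the dioxolanylmethyl chain; configuration as in the SMILES), via silyl ketene acetal 16 (not isolated)
Conditions: LiN(iPr)2 (3.5 equiv), Me3SiCl (4 equiv), THF, −78 °C, then 45 °C; aq. NH4Cl
Reagents that add atoms: none
Why: Ireland–Claisen rearrangement: kinetic enolization in THF gives the ketene acetal with the chain cis to the allyloxy oxygen, whose chair transition state with the (Z)-trisubstituted alkene sets the quaternary methyl carbon and its CH neighbour in the relative sense needed for cis-fused rings C and D, while 1,3-allylic strain holds the C–H of the amino carbon in the alkene plane so that the new bond should form anti to the bulky silylated carbamate nitrogen.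

Step 11
Reactants: 17 rearranged pent-4-enoic acid
Product: 19 methyl 3-[(2R)-3-methyl-5-oxo-4-(dioxolanylmethyl chain)-3-vinylpyrrolidin-2-yl]propanoate (ring C lactam), via amino acid 18 (not isolated)
Conditions: CF3CO2H, CH2Cl2, 0 °C; evaporate; EDC·HCl, HOAt, iPr2NEt, CH2Cl2, 0 °C to rt
Reagents that add atoms: none
Why: Acidolysis of the Boc group, then carbodiimide lactamization of the activated acid (five-membered ring, helped by the quaternary carbon) should outrun attack of the amine on the unactivated methyl ester.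

Step 12
Reactants: 19 ring C lactam; 20 (S)-4-methyl-1,3,2-dioxathiolane 2,2-dioxide
Product: 22 methyl 1,6-dimethyl-3-oxo-2-(dioxolanylmethyl chain)-1-vinyloctahydroindolizine-7-carboxylate (rings B and C; ring B substituents all equatorial), via sulfate monoester 21 (not isolated)
Conditions: LiN(SiMe3)2 (1.05 equiv) added to 19 + 20, THF/DMPU, −78 to 0 °C; then LiN(SiMe3)2 (1.3 equiv), −78 to 40 °C; then NaOMe (cat.), MeOH, rt
Reagents that add atoms: none
Why: Double displacement on a 1,2-cyclic sulfate: the lactam nitrogen opens it at CH2, the ester enolate then closes the piperidine by 6-exo-tet SN2 with inversion at the methyl-bearing carbon, and methoxide equilibrates the ester-bearing carbon to the equatorial isomer.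

Step 13
Reactants: 22 indolizidinone ester
Product: 23 amino alcohol (lactam carbonyl reduced to CH2; ester reduced to CH2OH)
Conditions: LiAlH4, THF, 0 to 65 °C
Reagents that add atoms: none
Why: LiAlH4 reduces the tertiary lactam to the amine and the ester to the primary alcohol in one operation, while the ketal, internal alkyne, vinyl group and silyl ether should not react.

Step 14
Reactants: 23 amino alcohol
Product: 24 tetracyclic enone alcohol (rings B and C, six-membered ring D with ketal, cyclopentenone ring E)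
Conditions: Co2(CO)8 (20 mol %), tetramethylthiourea, CO (1 atm), toluene, 70 °C
Reagents that add atoms: carbon monoxide [C-]#[O+]
Why: Intramolecular Pauson–Khand [2+2+1] reaction of the 1,7-enyne (alkyne–cobalt complex, alkene insertion, CO insertion, reductive elimination) should close the six-membered ring D and ring E, favoured by the quaternary carbon in the tether; the new ring-fusion CH is planarized later.

Step 15
Reactants: 24 tetracyclic enone alcohol
Product: 25 keto aldehyde
Conditions: Dess–Martin periodinane, NaHCO3, CH2Cl2, 0 °C to rt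
Reagents that add atoms: none
Why: Dess–Martin oxidation of the primary alcohol; the epimerizable α-carbon should keep the aldehyde equatorial, the configuration of the target.

Step 16
Reactants: 25 keto aldehyde
Product: 27 pentacyclic β-silyloxy ketone (ring A closed; OTIPS on the future enol carbon), via lithium aldolate 26 (not isolated)
Conditions: LiN(SiMe3)2 (1.1 equiv), THF, −78 °C; then iPr3SiOTf, 2,6-lutidine, −78 to −20 °C
Reagents that add atoms: triisopropylsilyl trifluoromethanesulfonate CC(C)[Si](OS(=O)(=O)C(F)(F)F)(C(C)C)C(C)C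
Why: Intramolecular aldol addition of the kinetic α′-lithium enolate of the cyclopentenone to the aldehyde closes seven-membered ring A, and silylation of the aldolate in the same flask blocks retro-aldol and dehydration.

Step 17
Reactants: 27 pentacyclic β-silyloxy ketone
Product: 28 ene-dione (six-membered ring D ketone unveiled)
Conditions: 1 M HCl, THF, rt
Reagents that add atoms: water O
Why: Acid hydrolysis of the dioxolane to the conjugated ketone; the TIPS and TBDPS ethers should survive.

Step 18
Reactants: 28 ene-dione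
Product: 30 ring-expanded dione (ring D now a cycloheptenone), via α-silyl ketone 29 (not isolated)
Conditions: Me3SiCHN2 (1.5 equiv), AlMe3 (2.5 equiv), CH2Cl2, −78 to −30 °C; then 0.5 M HCl, 0 °C
Reagents that add atoms: trimethylsilyldiazomethane C[Si](C)(C)C=[N+]=[N-]
Why: AlMe3 activates the ring D carbonyl, the diazo carbon adds, and loss of N2 is concerted with a 1,2-shift of the anti-periplanar ring CH2 from the carbonyl carbon to the new carbon, which forms the CH2–CH2 bond; the α-silyl ketone is protodesilylated at work-up. The closest known type is the Tiffeneau–Demjanov-type homologation of cyclic ketones with trimethylsilyldiazomethane and a Lewis acid. Ring D is closed in its seven-membered form by ring expansion through 1,2-alkyl migration; no new stereocentre remains, since the silyl-bearing carbon becomes CH2 and the existing centres are not touched. Regioselectivity: the other neighbour of the carbonyl carbon is the fully substituted sp2 carbon of the ene-dione, the β-carbon of the ring E cyclopentenone, whose migration would put positive charge next to that carbonyl, so only the CH2 should migrate. Chemoselectivity: the ring E carbonyl is a cyclopentenone flanked by two fully substituted carbons (one carries the silyloxy-bearing ring A carbon) and should resist addition, and the hindered tetrasubstituted alkene should not undergo dipolar cycloaddition. Excess AlMe3 holds the amine, and the aldehyde that would compete was consumed in step 16.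

Step 19
Reactants: 30 ring-expanded dione
Product: 33 dienyl triflate of the ring E ketone (ring D ketone free), via silyl enol ether 31 (not isolated), via silyl enol ether triflate 32 (not isolated)
Conditions: LiN(SiMe3)2 (1.05 equiv), Me3SiCl, THF, −78 °C; then KN(SiMe3)2 (1.3 equiv), PhNTf2, −78 to −40 °C; aq. citric acid
Reagents that add atoms: N-phenylbis(trifluoromethanesulfonimide) FC(F)(F)S(=O)(=O)N(c1ccccc1)S(=O)(=O)C(F)(F)F
Why: Sequential kinetic enolization: the first base removes a proton from the only α-CH2 of the cycloheptenone and Me3SiCl masks that ketone as its silyl enol ether, the second base then enolizes the cyclopentenone for O-triflation (the γ-derived dienyl triflate would serve equally), and the silyl enol ether is hydrolysed at work-up.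

Step 20
Reactants: 33 dienyl triflate
Product: 34 cyclopentadienyl methyl ester
Conditions: Pd(OAc)2 (10 mol %), dppf, CO (1 atm), MeOH, Et3N, DMF, 60 °C
Reagents that add atoms: carbon monoxide [C-]#[O+]; methanol CO
Why: Palladium-catalysed methoxycarbonylation of the vinyl triflate (oxidative addition, CO insertion, methanolysis of the acyl palladium).

Step 21
Reactants: 34 cyclopentadienyl methyl ester
Product: 35 diol (free primary alcohol and free ring A carbinol)
Conditions: Bu4NF, AcOH, THF, 0 °C to rt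
Reagents that add atoms: none
Why: Fluoride cleaves both silyl ethers, and the acetic acid buffer should keep the acidic cyclopentadiene from eliminating the carbinol oxygen.

Step 22
Reactants: 35 diol
Product: 37 target, via triketone 36 (not isolated)
Conditions: MnO2, CH2Cl2, rt
Reagents that add atoms: none
Why: MnO2 should oxidize only the allylic, diene-activated secondary alcohol, and the resulting triacylcyclopentadiene tautomerizes to the hydrogen-bonded 6-hydroxyfulvene, its thermodynamic form.

**Compound list**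

1 | but-3-yn-1-ol | C#CCCO | starting material
2 | tert-butyl(but-3-yn-1-yloxy)diphenylsilane | C#CCCO[Si](c1ccccc1)(c1ccccc1)C(C)(C)C | intermediate
3 | methyl 4-chloro-4-oxobutanoate | COC(=O)CCC(Cl)=O | starting material
4 | methyl 8-(tert-butyldiphenylsilyloxy)-4-oxooct-5-ynoate | COC(=O)CCC(=O)C#CCCO[Si](c1ccccc1)(c1ccccc1)C(C)(C)C | intermediate
5 | methyl 3-{2-[4-(tert-butyldiphenylsilyloxy)but-1-ynyl]-1,3-dioxolan-2-yl}propanoate | COC(=O)CCC1(OCCO1)C#CCCO[Si](c1ccccc1)(c1ccccc1)C(C)(C)C | intermediate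
6 | 3-{2-[4-(tert-butyldiphenylsilyloxy)but-1-ynyl]-1,3-dioxolan-2-yl}propanoic acid | OC(=O)CCC1(OCCO1)C#CCCO[Si](c1ccccc1)(c1ccccc1)C(C)(C)C | intermediate
7 | Boc-D-Glu(OMe)-OH, (R)-2-(tert-butoxycarbonylamino)-5-methoxy-5-oxopentanoic acid | COC(=O)CC[C@@H](NC(=O)OC(C)(C)C)C(O)=O | starting material
8 | Meldrum's acid, 2,2-dimethyl-1,3-dioxane-4,6-dione | CC1(C)OC(=O)CC(=O)O1 | starting material
9 | acyl Meldrum's acid of 7 | COC(=O)CC[C@@H](NC(=O)OC(C)(C)C)C(=O)C1C(=O)OC(C)(C)OC1=O | intermediate
10 | tert-butyl (2R)-2-(3-methoxy-3-oxopropyl)-3,5-dioxopyrrolidine-1-carboxylate | COC(=O)CC[C@H]1N(C(=O)OC(C)(C)C)C(=O)CC1=O | intermediate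
11 | tert-butyl (2R)-2-(3-methoxy-3-oxopropyl)-5-oxo-3-(tosyloxy)-2,5-dihydro-1H-pyrrole-1-carboxylate | COC(=O)CC[C@H]1N(C(=O)OC(C)(C)C)C(=O)C=C1OS(=O)(=O)c1ccc(C)cc1 | intermediate
12 | tert-butyl (2R)-2-(3-methoxy-3-oxopropyl)-3-methyl-5-oxo-2,5-dihydro-1H-pyrrole-1-carboxylate | COC(=O)CC[C@H]1N(C(=O)OC(C)(C)C)C(=O)C=C1C | intermediate
13 | methyl (4R,5Z)-4-(tert-butoxycarbonylamino)-5-methyl-7-oxohept-5-enoate | COC(=O)CC[C@@H](NC(=O)OC(C)(C)C)/C(C)=C\C=O | intermediate
14 | methyl (4R,5Z)-4-(tert-butoxycarbonylamino)-7-hydroxy-5-methylhept-5-enoate | COC(=O)CC[C@@H](NC(=O)OC(C)(C)C)/C(C)=C\CO | intermediate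
15 | allyl ester of acid 6 with alcohol 14 | COC(=O)CC[C@@H](NC(=O)OC(C)(C)C)/C(C)=C\COC(=O)CCC1(OCCO1)C#CCCO[Si](c1ccccc1)(c1ccccc1)C(C)(C)C | intermediate
16 | tris(trimethylsilyl) derivative of 15 (allyl ketene acetal with chain cis to the allyloxy oxygen; N-silyl carbamate; methyl ketene acetal) | COC(O[Si](C)(C)C)=CC[C@@H](N([Si](C)(C)C)C(=O)OC(C)(C)C)/C(C)=C\CO/C(O[Si](C)(C)C)=C\CC1(OCCO1)C#CCCO[Si](c1ccccc1)(c1ccccc1)C(C)(C)C | intermediate
17 | rearranged acid: 3-[(1R)-1-(Boc-amino)-4-methoxy-4-oxobutyl]-3-methyl-2-(dioxolanylmethyl chain)pent-4-enoic acid | OC(=O)[C@@H](CC1(OCCO1)C#CCCO[Si](c1ccccc1)(c1ccccc1)C(C)(C)C)[C@@](C=C)([C@H](NC(=O)OC(C)(C)C)CCC(=O)OC)C | intermediate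
18 | amino acid from 17 (present as trifluoroacetate) | OC(=O)[C@@H](CC1(OCCO1)C#CCCO[Si](c1ccccc1)(c1ccccc1)C(C)(C)C)[C@@](C=C)([C@H](N)CCC(=O)OC)C | intermediate
19 | ring C lactam: methyl 3-[(2R)-3-methyl-5-oxo-4-(dioxolanylmethyl chain)-3-vinylpyrrolidin-2-yl]propanoate | COC(=O)CC[C@H]1NC(=O)[C@@H](CC2(OCCO2)C#CCCO[Si](c2ccccc2)(c2ccccc2)C(C)(C)C)[C@]1(C=C)C | intermediate
20 | (S)-4-methyl-1,3,2-dioxathiolane 2,2-dioxide (cyclic sulfate of (S)-propane-1,2-diol) | C[C@H]1COS(=O)(=O)O1 | starting material
21 | lithium sulfate monoester of the N-(2-hydroxypropyl) lactam | [Li+].COC(=O)CC[C@H]1N(C[C@H](C)OS(=O)(=O)[O-])C(=O)[C@@H](CC2(OCCO2)C#CCCO[Si](c2ccccc2)(c2ccccc2)C(C)(C)C)[C@]1(C=C)C | intermediate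
22 | indolizidinone ester (rings B and C) | COC(=O)[C@@H]1C[C@H]2N(C[C@H]1C)C(=O)[C@@H](CC3(OCCO3)C#CCCO[Si](c3ccccc3)(c3ccccc3)C(C)(C)C)[C@]2(C=C)C | intermediate
23 | amino alcohol (indolizidine with CH2OH on ring B) | OC[C@@H]1C[C@H]2N(C[C@H]1C)C[C@@H](CC3(OCCO3)C#CCCO[Si](c3ccccc3)(c3ccccc3)C(C)(C)C)[C@]2(C=C)C | intermediate
24 | tetracyclic enone alcohol (Pauson–Khand product) | OC[C@@H]1C[C@H]2N(C[C@H]1C)C[C@H]3CC4(OCCO4)C5=C(CCO[Si](c6ccccc6)(c6ccccc6)C(C)(C)C)C(=O)CC5[C@@]23C | intermediate
25 | keto aldehyde | O=C[C@@H]1C[C@H]2N(C[C@H]1C)C[C@H]3CC4(OCCO4)C5=C(CCO[Si](c6ccccc6)(c6ccccc6)C(C)(C)C)C(=O)CC5[C@@]23C | intermediate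
26 | lithium aldolate (ring A closed) | [Li+].[O-]C1[C@@H]2C[C@H]3N(C[C@H]2C)C[C@H]4CC5(OCCO5)C6=C(CCO[Si](c7ccccc7)(c7ccccc7)C(C)(C)C)C(=O)C1C6[C@@]34C | intermediate
27 | pentacyclic β-triisopropylsilyloxy ketone with ketal | CC(C)[Si](OC1[C@@H]2C[C@H]3N(C[C@H]2C)C[C@H]4CC5(OCCO5)C6=C(CCO[Si](c7ccccc7)(c7ccccc7)C(C)(C)C)C(=O)C1C6[C@@]34C)(C(C)C)C(C)C | intermediate
28 | ene-dione (six-membered ring D ketone) | CC(C)[Si](OC1[C@@H]2C[C@H]3N(C[C@H]2C)C[C@H]4CC(=O)C5=C(CCO[Si](c6ccccc6)(c6ccccc6)C(C)(C)C)C(=O)C1C5[C@@]34C)(C(C)C)C(C)C | intermediate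
29 | α-trimethylsilyl cycloheptenone | CC(C)[Si](OC1[C@@H]2C[C@H]3N(C[C@H]2C)C[C@H]4CC([Si](C)(C)C)C(=O)C5=C(CCO[Si](c6ccccc6)(c6ccccc6)C(C)(C)C)C(=O)C1C5[C@@]34C)(C(C)C)C(C)C | intermediate
30 | ring-expanded dione (seven-membered ring D) | CC(C)[Si](OC1[C@@H]2C[C@H]3N(C[C@H]2C)C[C@H]4CCC(=O)C5=C(CCO[Si](c6ccccc6)(c6ccccc6)C(C)(C)C)C(=O)C1C5[C@@]34C)(C(C)C)C(C)C | intermediate
31 | trimethylsilyl enol ether of the ring D ketone | CC(C)[Si](OC1[C@@H]2C[C@H]3N(C[C@H]2C)C[C@H]4CC=C(O[Si](C)(C)C)C5=C(CCO[Si](c6ccccc6)(c6ccccc6)C(C)(C)C)C(=O)C1C5[C@@]34C)(C(C)C)C(C)C | intermediate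
32 | silyl enol ether dienyl triflate | CC(C)[Si](OC1[C@@H]2C[C@H]3N(C[C@H]2C)C[C@H]4CC=C(O[Si](C)(C)C)C5=C(CCO[Si](c6ccccc6)(c6ccccc6)C(C)(C)C)C(OS(=O)(=O)C(F)(F)F)=C1C5[C@@]34C)(C(C)C)C(C)C | intermediate
33 | keto dienyl triflate | CC(C)[Si](OC1[C@@H]2C[C@H]3N(C[C@H]2C)C[C@H]4CCC(=O)C5=C(CCO[Si](c6ccccc6)(c6ccccc6)C(C)(C)C)C(OS(=O)(=O)C(F)(F)F)=C1C5[C@@]34C)(C(C)C)C(C)C | intermediate
34 | cyclopentadienyl methyl ester | CC(C)[Si](OC1[C@@H]2C[C@H]3N(C[C@H]2C)C[C@H]4CCC(=O)C5=C(CCO[Si](c6ccccc6)(c6ccccc6)C(C)(C)C)C(C(=O)OC)=C1C5[C@@]34C)(C(C)C)C(C)C | intermediate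
35 | diol | OC1[C@@H]2C[C@H]3N(C[C@H]2C)C[C@H]4CCC(=O)C5=C(CCO)C(C(=O)OC)=C1C5[C@@]34C | intermediate
36 | triketone (keto tautomer of the target) | O=C1[C@@H]2C[C@H]3N(C[C@H]2C)C[C@H]4CCC(=O)C5=C(CCO)C(C(=O)OC)=C1C5[C@@]34C | intermediate
37 | target | COC(=O)C1=C(CCO)C2=C3C1=C(O)[C@@H]1C[C@H]4N(C[C@@H](CCC2=O)[C@@]34C)C[C@H]1C | target

**Count and risks**

Total step count: 22. Longest linear sequence: 18 steps (steps 5 to 22 from 7; the side chain of steps 1 to 4 enters at step 9).

Steps most likely to fail: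

Step 18. The diazoalkane may add to the ring E carbonyl instead, the amine may bind the Lewis acid so that no addition occurs, or the adduct may close to an epoxide instead of migrating. Fallback from 28, returning at 30: kinetic deprotonation at the only α-CH2 of the six-membered ring D ketone (LiN(SiMe3)2, Me3SiCl, THF, −78 °C) should give the silyl enol ether F1. Simmons–Smith cyclopropanation of this electron-rich alkene (Et2Zn, CH2I2) should give the siloxycyclopropane F2. Ito–Saegusa ring expansion with FeCl3 in DMF (alkoxy radical, β-scission of the ring-fusion bond) should give the β-chloro cycloheptanone F3, and NaOAc in MeOH should eliminate HCl to the cycloheptadienone F4. Conjugate reduction of its disubstituted enone with [(Ph3P)CuH]6 returns to 30.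

Step 16. The kinetic enolate may be quenched by proton transfer from the aldehyde α-C–H, or the strained seven-membered aldolate may revert before it is silylated. Fallback from 23, returning at 27: Dess–Martin oxidation should give the aldehyde F5, and CH2=CHMgBr the allylic alcohol F6 (either carbinol epimer serves). iPr3SiOTf and 2,6-lutidine should give the silyl ether F7. Ring-closing metathesis with the second-generation Grubbs catalyst (amine masked as its camphorsulfonate salt) should join the two vinyl groups to the cycloheptene F8, which is ring A. A Pauson–Khand reaction of F8 under the conditions of step 14 then builds the six-membered ring D and ring E on the ring A alkene and returns to 27.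

Step 12. The lactam anion may be alkylated on oxygen, or the secondary sulfate may undergo elimination instead of ring closure. Fallback from 19, returning at 22: NaH and (S)-2-methyloxirane in DMF should give the N-(2-hydroxypropyl) lactam F9 by epoxide opening at CH2. MsCl and Et3N should give the mesylate F10. KN(SiMe3)2 in THF then closes ring B by enolate SN2 with inversion, and NaOMe in MeOH equilibrates the ester-bearing carbon to return to 22.

**Further compounds**

F1 | step 18 | trimethylsilyl enol ether of 28 | CC(C)[Si](OC1[C@@H]2C[C@H]3N(C[C@H]2C)C[C@H]4C=C(O[Si](C)(C)C)C5=C(CCO[Si](c6ccccc6)(c6ccccc6)C(C)(C)C)C(=O)C1C5[C@@]34C)(C(C)C)C(C)C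
F2 | step 18 | siloxycyclopropane | CC(C)[Si](OC1[C@@H]2C[C@H]3N(C[C@H]2C)C[C@H]4C7CC7(O[Si](C)(C)C)C5=C(CCO[Si](c6ccccc6)(c6ccccc6)C(C)(C)C)C(=O)C1C5[C@@]34C)(C(C)C)C(C)C
F3 | step 18 | β-chloro cycloheptanone | CC(C)[Si](OC1[C@@H]2C[C@H]3N(C[C@H]2C)C[C@H]4C(Cl)CC(=O)C5=C(CCO[Si](c6ccccc6)(c6ccccc6)C(C)(C)C)C(=O)C1C5[C@@]34C)(C(C)C)C(C)C
F4 | step 18 | cycloheptadienone | CC(C)[Si](OC1[C@@H]2C[C@H]3N(C[C@H]2C)C[C@H]4C=CC(=O)C5=C(CCO[Si](c6ccccc6)(c6ccccc6)C(C)(C)C)C(=O)C1C5[C@@]34C)(C(C)C)C(C)C
F5 | step 16 | aldehyde from 23 | O=C[C@@H]1C[C@H]2N(C[C@H]1C)C[C@@H](CC3(OCCO3)C#CCCO[Si](c3ccccc3)(c3ccccc3)C(C)(C)C)[C@]2(C=C)C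
F6 | step 16 | allylic alcohol | OC(C=C)[C@@H]1C[C@H]2N(C[C@H]1C)C[C@@H](CC3(OCCO3)C#CCCO[Si](c3ccccc3)(c3ccccc3)C(C)(C)C)[C@]2(C=C)C
F7 | step 16 | triisopropylsilyl ether of the allylic alcohol | CC(C)[Si](OC(C=C)[C@@H]1C[C@H]2N(C[C@H]1C)C[C@@H](CC3(OCCO3)C#CCCO[Si](c3ccccc3)(c3ccccc3)C(C)(C)C)[C@]2(C=C)C)(C(C)C)C(C)C
F8 | step 16 | cycloheptene (ring A by metathesis) | CC(C)[Si](OC1[C@@H]2C[C@H]3N(C[C@H]2C)C[C@@H](CC5(OCCO5)C#CCCO[Si](c6ccccc6)(c6ccccc6)C(C)(C)C)[C@]3(C=C1)C)(C(C)C)C(C)C
F9 | step 12 | N-[(S)-2-hydroxypropyl] lactam | COC(=O)CC[C@H]1N(C[C@H](C)O)C(=O)[C@@H](CC2(OCCO2)C#CCCO[Si](c2ccccc2)(c2ccccc2)C(C)(C)C)[C@]1(C=C)C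
F10 | step 12 | mesylate of the hydroxypropyl lactam | COC(=O)CC[C@H]1N(C[C@H](C)OS(C)(=O)=O)C(=O)[C@@H](CC2(OCCO2)C#CCCO[Si](c2ccccc2)(c2ccccc2)C(C)(C)C)[C@]1(C=C)C
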